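The runs come from a simulation with constants of no real substance, noise included.

**Examiner:** Zeta holds a partner to starting material ratio of 6.40. What do you do with that ratio?

**Candidate:** I take [partner] as held at its charge, the pseudo-first-order case. Then the rate k[partner][starting material] integrates in closed form, and [starting material] falls exponentially. First I need k, from these runs.

| flask | starting material | partner | second substrate | remark | time |
|---|---|---|---|---|---|
| Thursday's | 0.32 M | 0.37 M | 0.32 M | run made earlier |  |
| Friday's | 0.32 M | 0.41 M | 0.32 M | run made earlier |  |
| Wednesday's | 0.32 M | 0.57 M | 0.32 M | run made earlier |  |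
| Sunday's | 0.32 M | 0.64 M | 0.24 M | run made earlier |  |
| zeta | 0.10 M | 0.640 M | 0.320 M |  | 25 min |
| eta | 0.080 M | 0.300 M | 1.20 M |  | 25 min |
| gamma | 0.32 M | 0.300 M | 0.100 M |  | 25 min |
| alpha | 0.32 M | 0.640 M | 0.320 M |  | 25 min |
| delta | 0.60 M | 0.640 M | 0.0800 M |  | 25 min |

| run | time / min | target / % |
|---|---|---|
| Thursday's | 2.50 | 10 |
| Thursday's | 5.00 | 17 |
| Thursday's | 8.00 | 23 |
| Thursday's | 10.0 | 28 |
| Thursday's | 12.0 | 30 |
| Friday's | 1.00 | 6 |
| Friday's | 2.00 | 8 |
| Friday's | 4.00 | 16 |
| Friday's | 6.00 | 20 |
| Friday's | 12.0 | 31 |
| Wednesday's | 1.00 | 7 |
| Wednesday's | 3.00 | 18 |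
| Wednesday's | 6.00 | 29 |
| Wednesday's | 8.00 | 36 |
| Wednesday's | 12.0 | 44 |
| Sunday's | 1.00 | 8 |
| Sunday's | 3.00 | 20 |
| Sunday's | 6.00 | 32 |
| Sunday's | 8.00 | 38 |
| Sunday's | 12.0 | 47 |

(each reading ± 1.5 percentage points)

- a reading or a percentage of target counts all its forms, free or not

1. all flasks from highest to lowest amount of target, in percent of the starting material charged, at 25 min (zeta / eta / gamma / alpha / delta)
2. the amount of target, in percent of the starting material charged of the flask you put first, at 25 min
3. the amount of target, in percent of the starting material charged of the flask you put last, at 25 min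

**Examiner:** Where does k come from?

**Candidate:** From the last reading of Wednesday's run, which has zeta's [second substrate]. There 44% of target at 12.0 min with 0.57 M of partner gives k = 0.0848 /M/min. Thursday's run, with 0.37 M of partner, gives 0.0803 /M/min, close enough to keep [partner] at the first power. So I carry the working half-life τ = ln(2)/(k[partner]), the time in which starting material falls by a factor 2 at the charged [partner]. For zeta, τ = 12.8 min.

**Examiner:** You read k over 12.0 min and use it over 25 min. Is that sound?

**Candidate:** That is the weak spot. Wednesday's first reading, 7% at 1.00 min, gives 0.127 /M/min, more than the later k. The constant so read falls with time, so my figure for 25 min reads high.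

**Examiner:** Your number for zeta?

**Candidate:** 25 min is 1.96 working half-lives, which gives 74.2% of target, on the high side.

**Examiner:** Does τ rank the flasks?

**Candidate:** Partly. Zeta, alpha and delta share 0.640 M of partner and so τ = 12.8 min, shorter than the τ = 27.3 min that eta and gamma share, so I put the first group above the second. Within each group τ is the same, so it parts neither group.

**Examiner:** And the forecast?

**Candidate:** It reads zeta > alpha > delta > eta > gamma, with 65% first and 34% last, and it cautions: “Eta and gamma could swap.” My figure for zeta stands higher than its 65%.

The flasks give zeta > alpha > delta > gamma > eta, from 70.3% in zeta down to 32.1% in eta, with gamma at 34.4%, so that pair falls the other way from the forecast.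

    starting material + partner ⇌ target (K = 3.30 /M, k = 0.00230 /M/s)
    second substrate + partner ⇌ second product (K = 0.730 /M, k = 0.00250 /M/s)
    partner → decomposition product (k = 4.50 × 10⁻⁷ /s)
    partner + target ⇌ idle adduct, settled at all times (K = 3.60 /M)

In zeta the second substrate + partner step had 89% of its turnover up to 25 min behind it by 5.00 min, and the starting material + partner step passed the midpoint of its own at 5.93 min. From 12.5 min to 25.0 min target in zeta rose from 54.5% to 70.3% of the starting material charged, while partner went from 73.4% to 69.8% of its own charge and idle adduct, counted within target, reached 43.4% of the starting material charged. Zeta's 29.7% of starting material left amounts to 1.75 working half-lives, against the 1.96 reckoned. The neighbour of zeta charged with 0.26 M of partner has τ = 31.4 min, which reckons 42.4% of target, and it gives 36.7%.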